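**Assumptions:** prostanoid numbering is used in the explanations (C1 = ester carbon, C7 = CH–OAc, C8–C12 = ring, C13–C20 = octenyl chain). Compound 1 is bought as the enantiopure TBS ether of (R)-4-hydroxycyclopent-2-enone. The route has not been run; selectivities are predictions.

## Retrosynthetic overview

1. The C10–I bond comes from a last-step α-iodination of the enone; both Z-alkenes come from one Lindlar semi-hydrogenation of a 5,14-diyne.
2. Key disconnection, C7–C8 (plus the C7 acetate): a SmI2 radical–polar crossover reductive aldol of α'-bromo enone 8 with ynal 12, acetylated in the same pot; it sets C7 and C8 from C12.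
3. Bromo enone 8 comes from (S)-4-hydroxy-4-(oct-2-ynyl)cyclopentenone 7, made by 1,3-carbonyl transposition of (R)-4-TBSO-cyclopentenone (propargylation anti to OTBS sets C12, then pentylation, desilylation, MnO2).
4. Ynal 12 comes from hex-5-ynoic acid, formaldehyde and methanol.
5. Rings: the single cyclopentenone ring is purchased; no ring-forming step.

## Route

**Step 1**
Reactants: 1, (R)-4-[(tert-butyldimethylsilyl)oxy]cyclopent-2-en-1-one; 2, propargyl bromide
Product: 3, (1S,4R)-4-[(tert-butyldimethylsilyl)oxy]-1-(prop-2-yn-1-yl)cyclopent-2-en-1-ol (OH cis to OTBS)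
Conditions: allenylmagnesium bromide (from 2, Mg, cat. HgCl2, Et2O), Et2O–THF, −78 °C
Reagents that add atoms: none
Why: Grignard propargylation: allenyl-MgBr reacts by SE2′ to give the homopropargyl carbinol by 1,2-addition, and attack anti to the C4 silyloxy group sets the C12 configuration.

**Step 2**
Reactants: 3; 4, 1-iodopentane
Product: 5, (1S,4R)-4-[(tert-butyldimethylsilyl)oxy]-1-(oct-2-yn-1-yl)cyclopent-2-en-1-ol
Conditions: n-BuLi (2.2 equiv), THF–DMPU, −78 → 0 °C; then 4, 0 °C → rt
Reagents that add atoms: none
Why: SN2 alkylation of the lithium acetylide (alkoxide/acetylide dianion) builds the oct-2-ynyl chain without the propargyl/allenyl ambiguity of a preformed octynyl nucleophile; no stereocenter is touched.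

**Step 3**
Reactants: 5
Product: 6, (1S,4R)-1-(oct-2-yn-1-yl)cyclopent-2-ene-1,4-diol (cis-diol)
Conditions: TBAF, THF, 0 °C → rt
Reagents that add atoms: none
Why: Fluoride-mediated desilylation frees the secondary allylic alcohol.

**Step 4**
Reactants: 6
Product: 7, (S)-4-hydroxy-4-(oct-2-yn-1-yl)cyclopent-2-en-1-one
Conditions: activated MnO2, CH2Cl2, rt
Reagents that add atoms: none
Why: Chemoselective MnO2 oxidation of the secondary allylic alcohol completes the 1,3-carbonyl transposition; the tertiary C12 carbinol is inert and cannot epimerise.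

**Step 5**
Reactants: 7
Product: 8, (4R)-5-bromo-4-hydroxy-4-(oct-2-yn-1-yl)cyclopent-2-en-1-one (mixture of C5 epimers)
Conditions: TMSOTf, Et3N, CH2Cl2, 0 °C; then NBS, THF, −78 °C; 1 M HCl work-up (removes O-TMS)
Reagents that add atoms: N-bromosuccinimide, O=C1CCC(=O)N1Br
Why: Soft enolisation can only give the cross-conjugated 2-silyloxydiene (C12 has no γ-H), and electrophilic bromination of this silyl enol ether occurs at C8; the C8 configuration is irrelevant because it is erased in step 9.

**Step 6**
Reactants: 9, hex-5-ynoic acid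
Product: 10, 7-hydroxyhept-5-ynoic acid
Conditions: n-BuLi (2.1 equiv), THF–DMPU, −78 → −20 °C; (CH2O)n, → rt; H3O+
Reagents that add atoms: paraformaldehyde (formaldehyde), C=O
Why: Hydroxymethylation of the carboxylate/acetylide dianion adds C7.

**Step 7**
Reactants: 10
Product: 11, methyl 7-hydroxyhept-5-ynoate
Conditions: MeOH, cat. H2SO4, rt
Reagents that add atoms: methanol, CO
Why: Fischer esterification; the propargylic alcohol is unaffected.

**Step 8**
Reactants: 11
Product: 12, methyl 7-oxohept-5-ynoate
Conditions: activated MnO2, CH2Cl2, rt (used immediately)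
Reagents that add atoms: none
Why: MnO2 oxidation of the propargylic alcohol gives the ynal without touching the ester.

**Step 9 (key step)**
Reactants: 8; 12
Product: 13, methyl (7R)-7-(acetyloxy)-7-[(1R,5R)-5-hydroxy-5-(oct-2-yn-1-yl)-2-oxocyclopent-3-en-1-yl]hept-5-ynoate
Conditions: SmI2 (2.2 equiv), THF, −78 °C, 5 min; then 12 (1.3 equiv), −78 °C; then Ac2O (4 equiv), −78 → −30 °C; pH 7 buffer
Reagents that add atoms: acetic anhydride, CC(=O)OC(C)=O
Why: Samarium Reformatsky-type reductive aldol: single-electron transfer cleaves C8–Br to the C8 α-keto radical, a second SmI2 converts it to the Sm(III) dienolate without base, and C7–C8 forms in a chair Zimmerman–Traxler transition state of the ring-locked E-enolate (anti aldol) with Sm(III) held by the enolate oxygen and the C12–OH so the aldehyde is delivered to the hydroxyl face (side chain cis to OH, trans to the octynyl chain); the Sm aldolate is acetylated in situ so the β-acetoxy ketone never meets base.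

**Step 10**
Reactants: 13
Product: 14, methyl (5Z,7S)-7-(acetyloxy)-7-[(1R,5R)-5-hydroxy-5-[(2Z)-oct-2-en-1-yl]-2-oxocyclopent-3-en-1-yl]hept-5-enoate
Conditions: H2 (1 atm, stopped at 2.0 equiv), Lindlar catalyst, quinoline, EtOAc, rt
Reagents that add atoms: none
Why: Lindlar syn semi-hydrogenation converts both alkynes to Z-alkenes in one operation; the poisoned catalyst should leave the enone and allylic acetate intact if uptake is monitored.

**Step 11**
Reactants: 14
Product: 15, 7-acetoxy-7,8-dihydroiodovulone I, methyl (5Z,7S)-7-(acetyloxy)-7-[(1R,5S)-5-hydroxy-3-iodo-5-[(2Z)-oct-2-en-1-yl]-2-oxocyclopent-3-en-1-yl]hept-5-enoate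
Conditions: I2 (2 equiv), pyridine, CH2Cl2, 0 °C → rt, dark
Reagents that add atoms: iodine, II
Why: Johnson α-iodination of the enone (pyridine conjugate addition, iodination of the enolate, elimination) places iodine only at C10 and creates no stereocenter.

The spatial arrangement at C12, C8 and C7 is unchanged from its creation to the target; the CIP letters change between 7, 8, 13, 14 and 15 only because substituent priorities change (Br, alkyne versus alkene, iodine).

## Compound list

1 | (R)-4-[(tert-butyldimethylsilyl)oxy]cyclopent-2-en-1-one | O=C1C=C[C@H](O[Si](C)(C)C(C)(C)C)C1 | starting material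
2 | propargyl bromide | C#CCBr | starting material
3 | (1S,4R)-4-[(tert-butyldimethylsilyl)oxy]-1-(prop-2-yn-1-yl)cyclopent-2-en-1-ol | C#CC[C@@]1(O)C=C[C@H](O[Si](C)(C)C(C)(C)C)C1 | intermediate
4 | 1-iodopentane | CCCCCI | starting material
5 | (1S,4R)-4-[(tert-butyldimethylsilyl)oxy]-1-(oct-2-yn-1-yl)cyclopent-2-en-1-ol | CCCCCC#CC[C@@]1(O)C=C[C@H](O[Si](C)(C)C(C)(C)C)C1 | intermediate
6 | (1S,4R)-1-(oct-2-yn-1-yl)cyclopent-2-ene-1,4-diol | CCCCCC#CC[C@@]1(O)C=C[C@H](O)C1 | intermediate
7 | (S)-4-hydroxy-4-(oct-2-yn-1-yl)cyclopent-2-en-1-one | CCCCCC#CC[C@@]1(O)C=CC(=O)C1 | intermediate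
8 | (4R)-5-bromo-4-hydroxy-4-(oct-2-yn-1-yl)cyclopent-2-en-1-one (C5 epimers) | CCCCCC#CC[C@@]1(O)C=CC(=O)C1Br | intermediate
9 | hex-5-ynoic acid | C#CCCCC(=O)O | starting material
10 | 7-hydroxyhept-5-ynoic acid | OCC#CCCCC(=O)O | intermediate
11 | methyl 7-hydroxyhept-5-ynoate | COC(=O)CCCC#CCO | intermediate
12 | methyl 7-oxohept-5-ynoate | COC(=O)CCCC#CC=O | intermediate
13 | methyl (7R)-7-(acetyloxy)-7-[(1R,5R)-5-hydroxy-5-(oct-2-yn-1-yl)-2-oxocyclopent-3-en-1-yl]hept-5-ynoate | CCCCCC#CC[C@@]1(O)C=CC(=O)[C@@H]1[C@H](C#CCCCC(=O)OC)OC(C)=O | intermediate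
14 | methyl (5Z,7S)-7-(acetyloxy)-7-[(1R,5R)-5-hydroxy-5-[(2Z)-oct-2-en-1-yl]-2-oxocyclopent-3-en-1-yl]hept-5-enoate | CCCCC/C=C\C[C@@]1(O)C=CC(=O)[C@@H]1[C@H](/C=C\CCCC(=O)OC)OC(C)=O | intermediate
15 | 7-acetoxy-7,8-dihydroiodovulone I | CCCCC/C=C\C[C@@]1(O)C=C(I)C(=O)[C@@H]1[C@H](/C=C\CCCC(=O)OC)OC(C)=O | target

## Summary

Total steps: 11. Longest linear sequence: 8 (steps 1–5, 9, 10, 11).

Steps most likely to fail:

1. **Step 9.** Risks are low anti/facial selectivity with the small alkynyl aldehyde, protonation of the Sm enolate by the free OH, and retro-aldol before acetylation. Fallback: drop the bromide/SET route and use a polar boron aldol. O-silylate 7, form the dicyclohexylboron E-enolate (Cy2BCl, Et3N), add 12 (tight chair, anti), then acetylate C7–OH separately and desilylate.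
2. **Step 10.** Risks are over-reduction of the enone, incomplete reduction of one alkyne, or allylic acetate hydrogenolysis. Fallback: set the alkene geometries before the fragments are joined. Lindlar-reduce 5 (no enone present) to the (Z)-octenyl series, and reduce 11 to methyl (Z)-7-hydroxyhept-5-enoate before oxidising it to the (Z)-enal, so no late hydrogenation is needed.
3. **Step 11.** Risks are base-induced loss of the C7 acetate to the cross-conjugated dienone, and 5-endo iodoetherification of the C12 homoallylic alcohol onto the 14Z alkene. Fallback: change the order and protection. Omit Ac2O in step 9 and keep C12–OH as a silyl ether from step 5, iodinate the silyl-protected 7-hydroxy compound after Lindlar reduction, then desilylate and acetylate C7–OH last under neutral conditions (lipase, vinyl acetate).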